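**Retrosynthetic overview**

- The strategy rests on the C3–C3a bond between the dihydrofuran ring and ring A, and on C9 (the exocyclic carbon on C3) at the carboxyl level. These are the C4–C4a bond and the C4 carbonyl of a (2S)-flavanone; shifting ring A from C4 to C3 contracts the pyranone to the trans 2-aryl-2,3-dihydrobenzofuran 3-ester, and flavanone C2 becomes C2 of the target.
- After the contraction: C9 ester → C9–OH, acylated with silyl-protected 4-hydroxybenzoic acid; C5–Br → alkyne (Sonogashira) → Z-alkenyl acetal (Lindlar) → Z-enal, unmasked last.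
- Before it: the flavanone comes from 6-bromo-8-methoxychromone and an arylboronic acid by enantioselective palladium-catalysed conjugate addition (sets C2); the chromone comes from brominated 2-hydroxy-3-methoxyacetophenone.
- Ring order: the pyranone ring is closed in step 2 and contracted to the dihydrofuran ring in step 6; both benzene rings are bought.

Key step: step 6

Assumption: the (R)-pyridine-oxazoline ligand is taken to give the 2S flavanone, by analogy with the facial sense of its (S)-antipode on 3-substituted cyclohexenones; the antipodal ligand would be used if the sense proved opposite.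

**Route**

Step 1
Reactants: 1 1-(2-hydroxy-3-methoxyphenyl)ethanone
Product: 2 1-(5-bromo-2-hydroxy-3-methoxyphenyl)ethanone
Conditions: NBS, MeCN, 0 °C to rt
Reagents that add atoms: N-bromosuccinimide, O=C1CCC(=O)N1Br
Why: Electrophilic aromatic bromination, in which the free phenol directs to its para position C5 (both ortho positions are substituted and C5 is meta to the acetyl group) and, without acid or radical initiation, the methyl ketone is not brominated.

Step 2
Reactants: 2 1-(5-bromo-2-hydroxy-3-methoxyphenyl)ethanone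
Product: 4 6-bromo-8-methoxy-4H-chromen-4-one, via enaminone 3 (not isolated)
Conditions: Me2NCH(OMe)2, toluene, 100 °C; concentrate; conc. HCl, CH2Cl2, 40 °C
Reagents that add atoms: N,N-dimethylformamide dimethyl acetal, COC(OC)N(C)C
Why: Enaminone route to chromones, in which the acetal condenses with the methyl ketone to the β-dimethylamino enone 3 and acid then drives conjugate addition of the phenol oxygen with loss of dimethylamine (addition–elimination, 6-endo closure) to the pyranone ring.

Step 3
Reactants: 5 2-methoxy-4-(4,4,5,5-tetramethyl-1,3,2-dioxaborolan-2-yl)phenol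
Product: 6 2-methoxy-4-(4,4,5,5-tetramethyl-1,3,2-dioxaborolan-2-yl)phenyl pivalate
Conditions: PivCl, Et3N, DMAP (cat.), CH2Cl2, 0 °C to rt
Reagents that add atoms: pivaloyl chloride, CC(C)(C)C(=O)Cl
Why: DMAP-catalysed O-acylation of the phenol, the pinacol boronate being inert to acyl chloride and amine base.

Step 4
Reactants: 6 2-methoxy-4-(4,4,5,5-tetramethyl-1,3,2-dioxaborolan-2-yl)phenyl pivalate
Product: 7 [3-methoxy-4-(pivaloyloxy)phenyl]boronic acid
Conditions: NaIO4, NH4OAc, acetone–H2O (1:1), rt
Reagents that add atoms: water, O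
Why: Oxidative deprotection of a pinacol boronate, in which periodate cleaves the pinacol set free in the hydrolysis equilibrium (glycol cleavage) and so drives the ester to the free boronic acid, the aryl pivalate being untouched near neutral pH.

Step 5
Reactants: 4 6-bromo-8-methoxy-4H-chromen-4-one; 7 [3-methoxy-4-(pivaloyloxy)phenyl]boronic acid
Product: 8 (2S)-6-bromo-8-methoxy-2-(3-methoxy-4-pivaloyloxyphenyl)chroman-4-one
Conditions: Pd(OCOCF3)2 (5 mol%), (R)-4-tert-butyl-2-(pyridin-2-yl)-4,5-dihydrooxazole (6 mol%), NH4PF6 (30 mol%), H2O (5 equiv), ClCH2CH2Cl, 60 °C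
Reagents that add atoms: none
Why: Palladium-catalysed enantioselective conjugate addition of an arylboronic acid to a chromone, in which the aryl group is transmetalated to cationic divalent palladium carrying the pyridine-oxazoline, the C2=C3 bond inserts with the face fixed by the tert-butyl group of the ligand (this sets C2 as S) and water protonates the palladium enolate, the C–Br bond surviving because the cycle does not pass through zerovalent palladium.

Step 6
Reactants: 8 (2S)-6-bromo-8-methoxy-2-(3-methoxy-4-pivaloyloxyphenyl)chroman-4-one; 9 trimethyl orthoformate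
Product: 11 methyl trans-(2S,3S)-5-bromo-7-methoxy-2-(3-methoxy-4-pivaloyloxyphenyl)-2,3-dihydro-1-benzofuran-3-carboxylate, via enol ether 10 (not isolated)
Conditions: HC(OMe)3 (solvent), conc. H2SO4 (cat.), rt; then PhI(OAc)2 (1.2 equiv), rt
Reagents that add atoms: trimethyl orthoformate (compound 9, also the solvent), COC(OC)OC
Why: Acid and the orthoformate turn the C4 ketone into its ketal and the enol ether 10; the trivalent iodine reagent adds to C3 of 10 anti to the C2 aryl group and methanol re-forms the C4 ketal, which places the C3–I bond equatorial and antiperiplanar to the C4–C4a bond. Ring A then shifts from C4 to C3 with expulsion of PhI (new C3–C3a bond, inversion at C3), and the exocyclic dimethoxycarbenium ion loses a methyl group to acetate to leave the methyl ester; the closest known reaction is the oxidative ring contraction of flavanones by PhI(OAc)2 or Tl(NO3)3 in trimethyl orthoformate. The dihydrofuran ring is not closed by a cyclisation but arises by the 1,2-aryl shift that expels C4 from the six-membered ring (contraction, six to five). C3 is the new stereocentre: anti attack of the iodane followed by migration with inversion puts the ester trans to the C2 aryl group, which is also the thermodynamically preferred arrangement, while C2 is not touched. The step needs migration of ring A instead of the C2 aryl group (isoflavone) or loss of H-2 (flavone); the ring oxygen ortho to C4a makes ring A a good migrating group, the pivalate makes ring C a poor one, and the conformer with equatorial aryl and equatorial iodane aligns only the C4–C4a bond. Integrity of C2 requires that ketalisation at room temperature outruns acid-induced opening of the pyranone to the chalcone, which is why the ketone is first stirred with acid and orthoformate before the oxidant is added.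

Step 7
Reactants: 11 methyl trans-(2S,3S)-5-bromo-7-methoxy-2-(3-methoxy-4-pivaloyloxyphenyl)-2,3-dihydro-1-benzofuran-3-carboxylate
Product: 12 4-[(2S,3R)-5-bromo-3-(hydroxymethyl)-7-methoxy-2,3-dihydro-1-benzofuran-2-yl]-2-methoxyphenol
Conditions: LiAlH4 (3 equiv), THF, −10 to 0 °C; aq. potassium sodium tartrate work-up
Reagents that add atoms: none
Why: Hydride reduction of both esters with LiAlH4, in which the methyl ester gives the C9 primary alcohol and the pivalate is cleaved to the phenol, fast enough at low temperature that neither the C–Br bond nor the two stereocentres are affected (the C3 descriptor changes from S to R by priority only).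

Step 8
Reactants: 12 4-[(2S,3R)-5-bromo-3-(hydroxymethyl)-7-methoxy-2,3-dihydro-1-benzofuran-2-yl]-2-methoxyphenol
Product: 13 (2S,3R)-5-bromo-2-[4-(tert-butyldimethylsilyloxy)-3-methoxyphenyl]-3-[(tert-butyldimethylsilyloxy)methyl]-7-methoxy-2,3-dihydro-1-benzofuran
Conditions: TBSCl (2.5 equiv), imidazole, DMF, rt
Reagents that add atoms: tert-butyldimethylsilyl chloride, CC(C)(C)[Si](C)(C)Cl
Why: Silylation of the phenol and the primary alcohol with TBSCl and imidazole (nucleophilic catalysis through the N-silylimidazolium ion), run to the bis-ether because the two hydroxyl groups cannot be told apart reliably in a direct monosilylation.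

Step 9
Reactants: 13 (2S,3R)-5-bromo-2-[4-(tert-butyldimethylsilyloxy)-3-methoxyphenyl]-3-[(tert-butyldimethylsilyloxy)methyl]-7-methoxy-2,3-dihydro-1-benzofuran
Product: 14 [(2S,3R)-5-bromo-2-[4-(tert-butyldimethylsilyloxy)-3-methoxyphenyl]-7-methoxy-2,3-dihydro-1-benzofuran-3-yl]methanol
Conditions: camphorsulfonic acid (10 mol%), MeOH–CH2Cl2 (1:1), 0 °C
Reagents that add atoms: none
Why: Acid-catalysed methanolysis of silyl ethers, which is far faster for a primary alkyl TBS ether than for an aryl TBS ether (the alkyl oxygen is the more basic one), so that only the C9 oxygen is set free.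

Step 10
Reactants: 15 4-hydroxybenzoic acid
Product: 17 4-(tert-butyldimethylsilyloxy)benzoic acid, via silyl ester 16 (not isolated)
Conditions: TBSCl (2.5 equiv), imidazole, DMF, rt; then AcOH–THF–H2O (3:1:1), rt
Reagents that add atoms: tert-butyldimethylsilyl chloride, CC(C)(C)[Si](C)(C)Cl
Why: Exhaustive silylation followed by selective hydrolysis of the labile silyl ester under mild aqueous acid, which leaves the aryl silyl ether in place.

Step 11
Reactants: 14 [(2S,3R)-5-bromo-2-[4-(tert-butyldimethylsilyloxy)-3-methoxyphenyl]-7-methoxy-2,3-dihydro-1-benzofuran-3-yl]methanol; 17 4-(tert-butyldimethylsilyloxy)benzoic acid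
Product: 18 [(2S,3R)-5-bromo-2-[4-(tert-butyldimethylsilyloxy)-3-methoxyphenyl]-7-methoxy-2,3-dihydro-1-benzofuran-3-yl]methyl 4-(tert-butyldimethylsilyloxy)benzoate
Conditions: EDC·HCl, DMAP (cat.), CH2Cl2, 0 °C to rt
Reagents that add atoms: none
Why: Steglich esterification, in which the carbodiimide activates the acid and DMAP transfers the acyl group to the primary C9 alcohol, so that the C9–O bond is never activated and substitution or elimination at C9 cannot occur.

Step 12
Reactants: 18 [(2S,3R)-5-bromo-2-[4-(tert-butyldimethylsilyloxy)-3-methoxyphenyl]-7-methoxy-2,3-dihydro-1-benzofuran-3-yl]methyl 4-(tert-butyldimethylsilyloxy)benzoate; 19 3,3-diethoxyprop-1-yne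
Product: 20 [(2S,3R)-2-[4-(tert-butyldimethylsilyloxy)-3-methoxyphenyl]-5-(3,3-diethoxyprop-1-yn-1-yl)-7-methoxy-2,3-dihydro-1-benzofuran-3-yl]methyl 4-(tert-butyldimethylsilyloxy)benzoate
Conditions: PdCl2(PhCN)2 (3 mol%), P(t-Bu)3·HBF4 (6 mol%), CuI (2 mol%), i-Pr2NH, 1,4-dioxane, degassed, rt to 40 °C
Reagents that add atoms: none
Why: Sonogashira coupling, in which the bulky electron-rich phosphine allows oxidative addition of the electron-rich aryl bromide to zerovalent palladium near room temperature and the copper acetylide of 19 is transferred and reductively eliminated, the ester, silyl ethers and acetal being inert to the amine base.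

Step 13
Reactants: 20 [(2S,3R)-2-[4-(tert-butyldimethylsilyloxy)-3-methoxyphenyl]-5-(3,3-diethoxyprop-1-yn-1-yl)-7-methoxy-2,3-dihydro-1-benzofuran-3-yl]methyl 4-(tert-butyldimethylsilyloxy)benzoate
Product: 21 [(2S,3R)-2-[4-(tert-butyldimethylsilyloxy)-3-methoxyphenyl]-5-[(Z)-3,3-diethoxyprop-1-en-1-yl]-7-methoxy-2,3-dihydro-1-benzofuran-3-yl]methyl 4-(tert-butyldimethylsilyloxy)benzoate
Conditions: H2 (1 atm), Pd/CaCO3 poisoned with Pb(OAc)2, quinoline, EtOAc, rt, stopped after one equivalent of H2
Reagents that add atoms: none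
Why: Lindlar semihydrogenation, in which syn addition of H2 on the poisoned palladium surface gives the Z alkene while lead and quinoline hold back over-reduction and hydrogenolysis of the benzylic C2–O bond.

Step 14
Reactants: 21 [(2S,3R)-2-[4-(tert-butyldimethylsilyloxy)-3-methoxyphenyl]-5-[(Z)-3,3-diethoxyprop-1-en-1-yl]-7-methoxy-2,3-dihydro-1-benzofuran-3-yl]methyl 4-(tert-butyldimethylsilyloxy)benzoate
Product: 22 [(2S,3R)-5-[(Z)-3,3-diethoxyprop-1-en-1-yl]-2-(4-hydroxy-3-methoxyphenyl)-7-methoxy-2,3-dihydro-1-benzofuran-3-yl]methyl 4-hydroxybenzoate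
Conditions: Bu4NF, AcOH (1:1), THF, 0 °C
Reagents that add atoms: none
Why: Fluoride cleavage of the two aryl silyl ethers (strong Si–F bond), buffered with acetic acid so that no free phenoxide attacks the aryl ester, the acetal being stable to this medium (any premature hydrolysis would only lead on to 23).

Step 15
Reactants: 22 [(2S,3R)-5-[(Z)-3,3-diethoxyprop-1-en-1-yl]-2-(4-hydroxy-3-methoxyphenyl)-7-methoxy-2,3-dihydro-1-benzofuran-3-yl]methyl 4-hydroxybenzoate
Product: 23 [(2S,3R)-2-(4-hydroxy-3-methoxyphenyl)-7-methoxy-5-[(Z)-3-oxoprop-1-en-1-yl]-2,3-dihydro-1-benzofuran-3-yl]methyl 4-hydroxybenzoate (CNP0400980.1)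
Conditions: pyridinium p-toluenesulfonate (cat.), acetone–H2O (10:1), 0 °C, exclusion of light
Reagents that add atoms: water, O
Why: Acid-catalysed acetal hydrolysis through the allylic oxocarbenium ion, which forms so easily that a weak pyridinium acid at low temperature in the dark should suffice and leave the Z alkene intact, and since only ethanol is released the labile Z enal need not survive any later reaction.

**Compound list**

1 | 1-(2-hydroxy-3-methoxyphenyl)ethanone | COc1cccc(C(C)=O)c1O | starting material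
2 | 1-(5-bromo-2-hydroxy-3-methoxyphenyl)ethanone | COc1cc(Br)cc(C(C)=O)c1O | intermediate
3 | (E)-1-(5-bromo-2-hydroxy-3-methoxyphenyl)-3-(dimethylamino)prop-2-en-1-one | COc1cc(Br)cc(C(=O)/C=C/N(C)C)c1O | intermediate
4 | 6-bromo-8-methoxy-4H-chromen-4-one | COc1cc(Br)cc2c(=O)ccoc12 | intermediate
5 | 2-methoxy-4-(4,4,5,5-tetramethyl-1,3,2-dioxaborolan-2-yl)phenol | COc1cc(B2OC(C)(C)C(C)(C)O2)ccc1O | starting material
6 | 2-methoxy-4-(4,4,5,5-tetramethyl-1,3,2-dioxaborolan-2-yl)phenyl pivalate | COc1cc(B2OC(C)(C)C(C)(C)O2)ccc1OC(=O)C(C)(C)C | intermediate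
7 | [3-methoxy-4-(pivaloyloxy)phenyl]boronic acid | COc1cc(B(O)O)ccc1OC(=O)C(C)(C)C | intermediate
8 | (2S)-6-bromo-8-methoxy-2-(3-methoxy-4-pivaloyloxyphenyl)chroman-4-one | COc1cc([C@H]2Oc3c(OC)cc(Br)cc3C(=O)C2)ccc1OC(=O)C(C)(C)C | intermediate
9 | trimethyl orthoformate | COC(OC)OC | starting material
10 | (2S)-6-bromo-4,8-dimethoxy-2-(3-methoxy-4-pivaloyloxyphenyl)-2H-chromene | COc1cc([C@H]2Oc3c(OC)cc(Br)cc3C(OC)=C2)ccc1OC(=O)C(C)(C)C | intermediate
11 | methyl trans-(2S,3S)-5-bromo-7-methoxy-2-(3-methoxy-4-pivaloyloxyphenyl)-2,3-dihydro-1-benzofuran-3-carboxylate | COc1cc([C@H]2Oc3c(OC)cc(Br)cc3[C@@H]2C(=O)OC)ccc1OC(=O)C(C)(C)C | intermediate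
12 | 4-[(2S,3R)-5-bromo-3-(hydroxymethyl)-7-methoxy-2,3-dihydro-1-benzofuran-2-yl]-2-methoxyphenol | COc1cc([C@H]2Oc3c(OC)cc(Br)cc3[C@@H]2CO)ccc1O | intermediate
13 | (2S,3R)-5-bromo-2-[4-(tert-butyldimethylsilyloxy)-3-methoxyphenyl]-3-[(tert-butyldimethylsilyloxy)methyl]-7-methoxy-2,3-dihydro-1-benzofuran | COc1cc([C@H]2Oc3c(OC)cc(Br)cc3[C@@H]2CO[Si](C)(C)C(C)(C)C)ccc1O[Si](C)(C)C(C)(C)C | intermediate
14 | [(2S,3R)-5-bromo-2-[4-(tert-butyldimethylsilyloxy)-3-methoxyphenyl]-7-methoxy-2,3-dihydro-1-benzofuran-3-yl]methanol | COc1cc([C@H]2Oc3c(OC)cc(Br)cc3[C@@H]2CO)ccc1O[Si](C)(C)C(C)(C)C | intermediate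
15 | 4-hydroxybenzoic acid | O=C(O)c1ccc(O)cc1 | starting material
16 | tert-butyldimethylsilyl 4-(tert-butyldimethylsilyloxy)benzoate | CC(C)(C)[Si](C)(C)OC(=O)c1ccc(O[Si](C)(C)C(C)(C)C)cc1 | intermediate
17 | 4-(tert-butyldimethylsilyloxy)benzoic acid | CC(C)(C)[Si](C)(C)Oc1ccc(C(=O)O)cc1 | intermediate
18 | [(2S,3R)-5-bromo-2-[4-(tert-butyldimethylsilyloxy)-3-methoxyphenyl]-7-methoxy-2,3-dihydro-1-benzofuran-3-yl]methyl 4-(tert-butyldimethylsilyloxy)benzoate | COc1cc([C@H]2Oc3c(OC)cc(Br)cc3[C@@H]2COC(=O)c2ccc(O[Si](C)(C)C(C)(C)C)cc2)ccc1O[Si](C)(C)C(C)(C)C | intermediate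
19 | 3,3-diethoxyprop-1-yne | C#CC(OCC)OCC | starting material
20 | [(2S,3R)-2-[4-(tert-butyldimethylsilyloxy)-3-methoxyphenyl]-5-(3,3-diethoxyprop-1-yn-1-yl)-7-methoxy-2,3-dihydro-1-benzofuran-3-yl]methyl 4-(tert-butyldimethylsilyloxy)benzoate | COc1cc([C@H]2Oc3c(OC)cc(C#CC(OCC)OCC)cc3[C@@H]2COC(=O)c2ccc(O[Si](C)(C)C(C)(C)C)cc2)ccc1O[Si](C)(C)C(C)(C)C | intermediate
21 | [(2S,3R)-2-[4-(tert-butyldimethylsilyloxy)-3-methoxyphenyl]-5-[(Z)-3,3-diethoxyprop-1-en-1-yl]-7-methoxy-2,3-dihydro-1-benzofuran-3-yl]methyl 4-(tert-butyldimethylsilyloxy)benzoate | COc1cc([C@H]2Oc3c(OC)cc(/C=C\C(OCC)OCC)cc3[C@@H]2COC(=O)c2ccc(O[Si](C)(C)C(C)(C)C)cc2)ccc1O[Si](C)(C)C(C)(C)C | intermediate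
22 | [(2S,3R)-5-[(Z)-3,3-diethoxyprop-1-en-1-yl]-2-(4-hydroxy-3-methoxyphenyl)-7-methoxy-2,3-dihydro-1-benzofuran-3-yl]methyl 4-hydroxybenzoate | COc1cc([C@H]2Oc3c(OC)cc(/C=C\C(OCC)OCC)cc3[C@@H]2COC(=O)c2ccc(O)cc2)ccc1O | intermediate
23 | [(2S,3R)-2-(4-hydroxy-3-methoxyphenyl)-7-methoxy-5-[(Z)-3-oxoprop-1-en-1-yl]-2,3-dihydro-1-benzofuran-3-yl]methyl 4-hydroxybenzoate | COc1cc([C@H]2Oc3c(OC)cc(/C=C\C=O)cc3[C@@H]2COC(=O)c2ccc(O)cc2)ccc1O | target

**Step count**

Total: 15 steps. Longest linear sequence: 12 steps (steps 1, 2, 5, 6, 7, 8, 9, 11, 12, 13, 14, 15).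

**Steps most likely to fail**

1. Step 6 (ring contraction). The C2 aryl group may migrate instead of ring A, H-2 may be lost to give the flavone, or acid may open the pyranone before ketalisation and erode the C2 configuration. The fallback sets out from 8 and comes back at 11, and replaces the iodane-induced shift by a Wolff ring contraction. The lithium enolate of 8 (LiN(SiMe3)2, THF, −78 °C, kept cold to hold back retro-oxa-Michael opening) is acylated with CF3CO2CH2CF3 to (2S)-6-bromo-8-methoxy-2-(3-methoxy-4-pivaloyloxyphenyl)-3-(trifluoroacetyl)chroman-4-one F1. Deacylative diazo transfer (MsN3, Et3N, MeCN) then gives (2R)-6-bromo-3-diazo-8-methoxy-2-(3-methoxy-4-pivaloyloxyphenyl)chroman-4-one F2 (same spatial arrangement at C2, descriptor changed by priority). Irradiation in methanol triggers the Wolff rearrangement: the same ring A carbon moves from C4 to the C3 carbene centre and gives (2R)-5-bromo-7-methoxy-2-(3-methoxy-4-pivaloyloxyphenyl)-3-(oxomethylidene)-2,3-dihydro-1-benzofuran F3. Methanol traps this ketene as a mixture of 11 and its cis epimer, methyl (2S,3R)-5-bromo-7-methoxy-2-(3-methoxy-4-pivaloyloxyphenyl)-2,3-dihydro-1-benzofuran-3-carboxylate F4. DBU in toluene should equilibrate the mixture to the trans ester 11; opening of the five-membered ring from the ester enolate is stereoelectronically disfavoured, so C2 should hold.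

2. Step 15 (acetal hydrolysis). The Z double bond may isomerise to E in the protonated enal or oxocarbenium ion, whose C=C bond is weakened by the ring oxygen para to the side chain. The fallback sets out from 18 and comes back at 23, and avoids acid by reaching the aldehyde through oxidation. Sonogashira coupling of 18 with prop-2-yn-1-ol (same catalyst system as step 12) gives [(2S,3R)-2-[4-(tert-butyldimethylsilyloxy)-3-methoxyphenyl]-5-(3-hydroxyprop-1-yn-1-yl)-7-methoxy-2,3-dihydro-1-benzofuran-3-yl]methyl 4-(tert-butyldimethylsilyloxy)benzoate F5. Lindlar semihydrogenation gives the (Z)-3-hydroxyprop-1-en-1-yl compound F6. Dess–Martin periodinane buffered with NaHCO3 in CH2Cl2 at 0 °C oxidises the allylic alcohol to the bis-silylated (Z)-3-oxoprop-1-en-1-yl compound F7. Et3N·3HF in THF at 0 °C in the dark then removes both silyl groups to give 23.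

3. Step 5 (asymmetric conjugate addition). Facial discrimination may be insufficient, or insertion sluggish, with the 6-bromo-8-methoxy chromone. The fallback sets out from 4 and 7 and comes back at 8, and sets C2 by kinetic resolution instead of by the addition. Pd(OCOCF3)2 with 2,2'-bipyridine under otherwise the same conditions gives racemic 6-bromo-8-methoxy-2-(3-methoxy-4-pivaloyloxyphenyl)chroman-4-one F8. Asymmetric transfer hydrogenation with RuCl(p-cymene)[(R,R)-TsDPEN] and HCO2H/Et3N is expected to reduce only the 2R enantiomer, giving cis-(2R,4R)-6-bromo-4-hydroxy-8-methoxy-2-(3-methoxy-4-pivaloyloxyphenyl)chromane F9. The unreacted ketone 8 is separated from F9 by chromatography and its enantiomeric purity checked by HPLC on a chiral phase.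

**Further compounds**

F1 | step 6 | (2S)-6-bromo-8-methoxy-2-(3-methoxy-4-pivaloyloxyphenyl)-3-(trifluoroacetyl)chroman-4-one (C3 epimers and enol form) | COc1cc([C@H]2Oc3c(OC)cc(Br)cc3C(=O)C2C(=O)C(F)(F)F)ccc1OC(=O)C(C)(C)C
F2 | step 6 | (2R)-6-bromo-3-diazo-8-methoxy-2-(3-methoxy-4-pivaloyloxyphenyl)chroman-4-one | COc1cc([C@H]2Oc3c(OC)cc(Br)cc3C(=O)C2=[N+]=[N-])ccc1OC(=O)C(C)(C)C
F3 | step 6 | (2R)-5-bromo-7-methoxy-2-(3-methoxy-4-pivaloyloxyphenyl)-3-(oxomethylidene)-2,3-dihydro-1-benzofuran | COc1cc([C@H]2Oc3c(OC)cc(Br)cc3C2=C=O)ccc1OC(=O)C(C)(C)C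
F4 | step 6 | methyl cis-(2S,3R)-5-bromo-7-methoxy-2-(3-methoxy-4-pivaloyloxyphenyl)-2,3-dihydro-1-benzofuran-3-carboxylate | COc1cc([C@H]2Oc3c(OC)cc(Br)cc3[C@H]2C(=O)OC)ccc1OC(=O)C(C)(C)C
F5 | step 15 | [(2S,3R)-2-[4-(tert-butyldimethylsilyloxy)-3-methoxyphenyl]-5-(3-hydroxyprop-1-yn-1-yl)-7-methoxy-2,3-dihydro-1-benzofuran-3-yl]methyl 4-(tert-butyldimethylsilyloxy)benzoate | COc1cc([C@H]2Oc3c(OC)cc(C#CCO)cc3[C@@H]2COC(=O)c2ccc(O[Si](C)(C)C(C)(C)C)cc2)ccc1O[Si](C)(C)C(C)(C)C
F6 | step 15 | [(2S,3R)-2-[4-(tert-butyldimethylsilyloxy)-3-methoxyphenyl]-5-[(Z)-3-hydroxyprop-1-en-1-yl]-7-methoxy-2,3-dihydro-1-benzofuran-3-yl]methyl 4-(tert-butyldimethylsilyloxy)benzoate | COc1cc([C@H]2Oc3c(OC)cc(/C=C\CO)cc3[C@@H]2COC(=O)c2ccc(O[Si](C)(C)C(C)(C)C)cc2)ccc1O[Si](C)(C)C(C)(C)C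
F7 | step 15 | [(2S,3R)-2-[4-(tert-butyldimethylsilyloxy)-3-methoxyphenyl]-7-methoxy-5-[(Z)-3-oxoprop-1-en-1-yl]-2,3-dihydro-1-benzofuran-3-yl]methyl 4-(tert-butyldimethylsilyloxy)benzoate | COc1cc([C@H]2Oc3c(OC)cc(/C=C\C=O)cc3[C@@H]2COC(=O)c2ccc(O[Si](C)(C)C(C)(C)C)cc2)ccc1O[Si](C)(C)C(C)(C)C
F8 | step 5 | racemic 6-bromo-8-methoxy-2-(3-methoxy-4-pivaloyloxyphenyl)chroman-4-one | COc1cc(C2Oc3c(OC)cc(Br)cc3C(=O)C2)ccc1OC(=O)C(C)(C)C
F9 | step 5 | cis-(2R,4R)-6-bromo-4-hydroxy-8-methoxy-2-(3-methoxy-4-pivaloyloxyphenyl)chromane | COc1cc([C@@H]2Oc3c(OC)cc(Br)cc3[C@H](O)C2)ccc1OC(=O)C(C)(C)C
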